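# Proposed synthesis of CNP0256150.1 by desymmetrising monoacylation of a 2‑arylglycerol

## Analysis of the target

Target 15 is a thymol-type ester with one benzene ring (ring A) carrying, in thymol numbering, CH3 at C1, the tiglate oxygen at C3, the side chain at C4 and OCH3 at C6. The only other ring is the oxirane O–C8–C9. C8 is quaternary and is the single stereocentre, (R); it is bonded to ring A, the oxirane oxygen, the oxirane CH2 (C9) and the CH2O‑isobutyrate arm (C10). No second stereocentre exists to relay from, so the configuration has to come from a catalyst. The E‑alkene of the tiglate arrives ready-made with the acyl group.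

The sensitive groups are:
- the benzylic, fully substituted oxirane on an electron-rich ring, which acid opens or rearranges;
- a phenoxide ortho to that oxirane, which can push out the C8–O bond through an ortho-quinone methide;
- the aryl ester, which is an activated ester;
- the isobutyrate, which can shift between 1,3-related oxygens.

The difficulty is that C9 and C10 are both CH2–O groups. Any intermediate in which the ester can move to the other arm loses the stereochemical information.

The strategy rests on the same fact. Opening the O–C9 bond and removing the acyl group from O10 leaves C8 with two identical CH2OH arms and a mirror plane. The stereocentre is therefore only the question of which arm is acylated.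

## Retrosynthetic reasoning

**15 ⇒ 11 + 12 (C3–O acyl bond).** The aryl tiglate is the most electrophilic carbonyl in the molecule and cannot be carried through an organometallic step, so it is cut last. The phenol stays masked as a triisopropylsilyl ether in 11. The forward step has to exchange silyl for tigloyl in one flask, so that the phenoxide 14 meets an acyl donor (13, made from 12) the moment it forms and cannot ionise the neighbouring oxirane.

**11 ⇒ 10 (O–C9 bond of the oxirane).** The oxirane is opened at O–C9 and not at O–C8. In the forward closure the tertiary oxygen attacks C9, none of the four bonds at C8 is touched, and the configuration of 10 passes unchanged into 11. The closure must be neutral, because base would move the isobutyryl group from O10 to O9 and so give the enantiomer.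

**10 ⇒ 8 + 9 (O10–acyl bond, the key disconnection).** Removing the isobutyryl group gives triol 8, which is achiral with two enantiotopic CH2OH arms. Installing the ester that the target needs is then itself the stereo-defining event. No arm-differentiating protecting group is used. The forward step needs a chiral Lewis acid that selects the pro‑R arm and stops at the monoester.

**8 ⇒ 7 ⇒ 3 + 4 (ring A–C8 bond).** The C4–C8 bond is the only C–C bond joining the side chain to the ring. Cutting it gives the symmetric ketone 4, which delivers C8, C9, C10 and all three oxygens in one piece and guarantees the mirror plane. The aryl nucleophile comes from bromide 3 by halogen–metal exchange (5, then 6). Addition has to beat enolisation of 4, and hydrolysis of acetonide 7 has to spare the tertiary benzylic alcohol and the aryl silyl ether.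

**3 ⇒ 2 ⇒ 1 (O–Si and C–Br bonds).** Phenol 1 is brominated while the hydroxyl is still free, so that it directs the halogen to the required ortho position. Silylation then gives 3.

## Alternatives that were turned down

**Alternative 1: asymmetric methylene transfer to an aryl ketone.**
- Disconnection: C8–C9 and O–C9, back to ketone A2, 2‑[5‑methoxy‑4‑methyl‑2‑(triisopropylsilyloxy)phenyl]‑2‑oxoethyl 2‑methylpropanoate.
- Forward key step: dimethylsulfoxonium methylide A3 adds to A2 under LaLi3(binaphtholate)3 with a triarylphosphine oxide. This closes the oxirane and sets C8 in one step, giving A1, which is the same structure as 11.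
- For: it is the shortest route to the protected oxirane, with no diol stage, no acyl-shift problem and a catalytic stereo step.
- Against: the catalyst distinguishes a methyl group from a larger group. In A2 it would have to tell a CH2O‑acyl group from an ortho-substituted aryl group, which is outside that pattern. A2 also has an acidic α‑acyloxy CH2 and an ester that the basic ylide can attack. Excess ylide can expand the product oxirane to an oxetane.
- Comparison: it is stronger on step count. The chosen route instead places the stereo step on a substrate class (2‑substituted glycerols) for which chelation-directed acylation was designed, and keeps nucleophilic base away from the ester.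

**Alternative 2: enantioselective ortho-Friedel–Crafts reaction with bromopyruvate.**
- Disconnection: C4–C8.
- Forward key step: phenol 1 adds through its free ortho carbon to the ketone of ethyl 3‑bromo‑2‑oxopropanoate A5 under Ti(OiPr)4 and binaphthol. The product is A4, ethyl (2S)‑3‑bromo‑2‑hydroxy‑2‑(2‑hydroxy‑5‑methoxy‑4‑methylphenyl)propanoate.
- For: no protecting group and no organometallic are needed, the hydroxyl directs ortho, and the C–C bond and the stereocentre are made in the first step.
- Against: A5 is also an alkylating agent, so O‑alkylation of the phenol competes. In A4 the free phenol sits next to an ester and a bromohydrin, so lactonisation and ring closure to a benzofuran compete. The ester must then be reduced in the presence of the bromide or oxirane. Enantioselectivity with A5, which is less activated than trifluoropyruvate or glyoxylate, is not assured.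
- Comparison: it is as short or shorter and sets the stereocentre earlier. The chosen route offers only two mild, non-redox steps after the stereocentre is set.

**Alternative 3: palladium dynamic kinetic oxygenation of a racemic vinyl oxirane.**
- Disconnection: the C8–O bond, back to racemic A7, 2‑ethenyl‑2‑[5‑methoxy‑4‑methyl‑2‑(triisopropylsilyloxy)phenyl]oxirane.
- Forward key step: Pd2(dba)3 with a chiral cyclohexanediyl bis(2‑diphenylphosphinobenzamide) ligand and catalytic BEt3 ionises A7. A hydrogencarbonate-derived oxygen adds at the aryl-bearing terminus and gives A6, (2R)‑2‑[5‑methoxy‑4‑methyl‑2‑(triisopropylsilyloxy)phenyl]but‑3‑ene‑1,2‑diol.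
- For: this reaction type reliably gives tertiary vinyl glycols in high enantiomeric purity from racemic material.
- Against: the vinyl group carries one carbon too many. It must be cleaved oxidatively next to an electron-rich arene and reduced, with the two oxygenated arms kept apart by protection. That adds at least four steps and in the end arrives at the same diol monoester 10. Attack at the hindered aryl-bearing terminus is also less certain with an ortho-substituted aryl group.
- Comparison: it is probably the stronger method for predictable enantiocontrol. The chosen route wastes no carbon and reaches 10 in one step from an achiral triol.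

Key step: step 5

## Route

Assumption: the (R,R)-bis(oxazoline) is written as the ligand that acylates the pro‑R arm. The sense of induction with an ortho-silyloxyaryl substituent is not secure, and the equally available (S,S)-ligand is used if the first run shows the opposite sense.

**Step 1**
Reactants: 1 4‑methoxy‑3‑methylphenol
Product: 2 2‑bromo‑4‑methoxy‑5‑methylphenol
Conditions: NBS (1.0 equiv), MeCN, −20 → 0 °C, dark
Reagents that add atoms: N‑bromosuccinimide, O=C1CCC(=O)N1Br
Why: Electrophilic aromatic bromination directed by the free hydroxyl, whose para position is blocked by OCH3. Of the two ortho positions, the one para to the methyl group is more activated and unhindered, while the other is flanked by OH and CH3.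

**Step 2**
Reactants: 2 2‑bromo‑4‑methoxy‑5‑methylphenol
Product: 3 (2‑bromo‑4‑methoxy‑5‑methylphenoxy)triisopropylsilane
Conditions: TIPSCl, imidazole, DMF, rt
Reagents that add atoms: triisopropylsilyl chloride, CC(C)[Si](Cl)(C(C)C)C(C)C
Why: Standard phenol silylation. The bulky triisopropylsilyl group is chosen because it resists shifts to carbanion or alkoxide in step 3 yet is cleaved by fluoride at the end.

**Step 3**
Reactants: 3 (2‑bromo‑4‑methoxy‑5‑methylphenoxy)triisopropylsilane; 4 2,2‑dimethyl‑1,3‑dioxan‑5‑one
Product: 7 5‑[5‑methoxy‑4‑methyl‑2‑(triisopropylsilyloxy)phenyl]‑2,2‑dimethyl‑1,3‑dioxan‑5‑ol, via aryllithium 5 (not isolated), via arylmagnesium bromide 6 (not isolated)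
Conditions: n‑BuLi, THF, −78 °C; MgBr2·OEt2, −78 °C; then 4, −78 → −20 °C; H2O quench
Reagents that add atoms: none
Why: Bromine–lithium exchange at −78 °C is faster than the retro-Brook silyl shift, and transmetallation to magnesium gives a less basic aryl nucleophile for Grignard addition to the symmetric ketone. Low temperature holds back enolisation of 4 and silyl transfer to the new alkoxide.

**Step 4**
Reactants: 7 5‑[5‑methoxy‑4‑methyl‑2‑(triisopropylsilyloxy)phenyl]‑2,2‑dimethyl‑1,3‑dioxan‑5‑ol
Product: 8 2‑[5‑methoxy‑4‑methyl‑2‑(triisopropylsilyloxy)phenyl]propane‑1,2,3‑triol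
Conditions: AcOH/THF/H2O (3:1:1), 35 °C
Reagents that add atoms: none
Why: Acid-catalysed acetal hydrolysis. The two inductively withdrawing CH2O groups disfavour ionisation of the tertiary benzylic alcohol, and the aryl triisopropylsilyl ether is stable to aqueous acetic acid.

**Step 5 (key step)**
Reactants: 8 2‑[5‑methoxy‑4‑methyl‑2‑(triisopropylsilyloxy)phenyl]propane‑1,2,3‑triol; 9 2‑methylpropanoyl chloride
Product: 10 (2R)‑2,3‑dihydroxy‑2‑[5‑methoxy‑4‑methyl‑2‑(triisopropylsilyloxy)phenyl]propyl 2‑methylpropanoate
Conditions: CuCl2 (10 mol%), 2,2'‑isopropylidenebis[(4R)‑4‑phenyl‑2‑oxazoline] (11 mol%), Et3N (1.1 equiv), 9 (1.0 equiv, slow addition), THF, −40 °C; cold aq. NH4Cl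
Reagents that add atoms: none
Why: CuCl2 and the bis(oxazoline) form a chiral divalent-copper Lewis acid that binds the tertiary hydroxyl and one primary hydroxyl of 8 as a five-membered chelate; binding acidifies that primary OH, Et3N removes its proton, and the copper alkoxide is acylated by 9 faster than any unbound hydroxyl. The closest known reaction type is the copper bis(oxazoline)-catalysed enantioselective monobenzoylation of 2‑substituted glycerols and meso‑1,2‑diols. No ring is closed; one O10–acyl bond is formed. C8 becomes stereogenic under catalyst control: once bound, the two arms are diastereotopic, and the 4‑phenyl groups of the ligand allow only the chelate that places the bulky aryl group in an open quadrant, so the pro‑R arm is acylated. The step needs selection between enantiotopic arms, primary over tertiary hydroxyl, and mono- over diacylation; the tertiary hydroxyl is too hindered to react. The monoester still offers a 1,2‑diol to copper, so overacylation is not stopped by loss of chelation; it is limited by using one equivalent of 9, by the stronger binding of the triol, and because the arm left free in 10 is the one the catalyst disfavours. The minor enantiomer is therefore the one consumed preferentially to the achiral diester, which should raise the enantiomeric purity of 10. Low temperature and slow addition keep uncatalysed acylation and ketene formation from 9 and Et3N below the catalysed rate.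

**Step 6**
Reactants: 10 (2R)‑2,3‑dihydroxy‑2‑[5‑methoxy‑4‑methyl‑2‑(triisopropylsilyloxy)phenyl]propyl 2‑methylpropanoate
Product: 11 {(2R)‑2‑[5‑methoxy‑4‑methyl‑2‑(triisopropylsilyloxy)phenyl]oxiran‑2‑yl}methyl 2‑methylpropanoate
Conditions: PPh3, DIAD, toluene, 0 °C → rt
Reagents that add atoms: none
Why: Mitsunobu cyclodehydration of a 1,2‑diol: the phosphine–azodicarboxylate betaine activates the unhindered primary hydroxyl as its oxyphosphonium, and the tertiary oxygen displaces Ph3PO at C9 in a 3‑exo‑tet closure. No bond to C8 is broken, so its configuration is carried over, and the absence of base keeps the isobutyryl group on O10.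

**Step 7**
Reactants: 11 {(2R)‑2‑[5‑methoxy‑4‑methyl‑2‑(triisopropylsilyloxy)phenyl]oxiran‑2‑yl}methyl 2‑methylpropanoate; 12 (2E)‑2‑methylbut‑2‑enoyl chloride
Product: 15 2‑[(2R)‑2‑{[(2‑methylpropanoyl)oxy]methyl}oxiran‑2‑yl]‑4‑methoxy‑5‑methylphenyl (2E)‑2‑methylbut‑2‑enoate, via tigloyl fluoride 13 (not isolated), via cesium phenolate 14 (not isolated)
Conditions: CsF (4 equiv), 12 (1.3 equiv), MeCN, rt; then 11, MeCN–DMF, 0 °C → rt
Reagents that add atoms: none
Why: Fluoride-mediated silyl-to-acyl exchange: CsF first converts 12 into acyl fluoride 13, and the excess fluoride then cleaves the aryl O–Si bond. Phenolate 14 is acylated by 13 as it forms, releasing fluoride again, so it has no time to ionise the neighbouring oxirane; C8, the oxirane and the isobutyrate are not touched.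

## Compound list

1 | 4‑methoxy‑3‑methylphenol | Cc1cc(O)ccc1OC | starting material
2 | 2‑bromo‑4‑methoxy‑5‑methylphenol | Oc1cc(C)c(OC)cc1Br | intermediate
3 | (2‑bromo‑4‑methoxy‑5‑methylphenoxy)triisopropylsilane | CC(C)[Si](C(C)C)(C(C)C)Oc1cc(C)c(OC)cc1Br | intermediate
4 | 2,2‑dimethyl‑1,3‑dioxan‑5‑one | CC1(C)OCC(=O)CO1 | starting material
5 | [5‑methoxy‑4‑methyl‑2‑(triisopropylsilyloxy)phenyl]lithium | CC(C)[Si](C(C)C)(C(C)C)Oc1cc(C)c(OC)cc1[Li] | intermediate
6 | [5‑methoxy‑4‑methyl‑2‑(triisopropylsilyloxy)phenyl]magnesium bromide | CC(C)[Si](C(C)C)(C(C)C)Oc1cc(C)c(OC)cc1[Mg]Br | intermediate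
7 | 5‑[5‑methoxy‑4‑methyl‑2‑(triisopropylsilyloxy)phenyl]‑2,2‑dimethyl‑1,3‑dioxan‑5‑ol | CC(C)[Si](C(C)C)(C(C)C)Oc1cc(C)c(OC)cc1C1(O)COC(C)(C)OC1 | intermediate
8 | 2‑[5‑methoxy‑4‑methyl‑2‑(triisopropylsilyloxy)phenyl]propane‑1,2,3‑triol | CC(C)[Si](C(C)C)(C(C)C)Oc1cc(C)c(OC)cc1C(O)(CO)CO | intermediate
9 | 2‑methylpropanoyl chloride (isobutyryl chloride) | CC(C)C(=O)Cl | starting material
10 | (2R)‑2,3‑dihydroxy‑2‑[5‑methoxy‑4‑methyl‑2‑(triisopropylsilyloxy)phenyl]propyl 2‑methylpropanoate | CC(C)[Si](C(C)C)(C(C)C)Oc1cc(C)c(OC)cc1[C@](O)(COC(=O)C(C)C)CO | intermediate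
11 | {(2R)‑2‑[5‑methoxy‑4‑methyl‑2‑(triisopropylsilyloxy)phenyl]oxiran‑2‑yl}methyl 2‑methylpropanoate | CC(C)[Si](C(C)C)(C(C)C)Oc1cc(C)c(OC)cc1[C@]1(COC(=O)C(C)C)CO1 | intermediate
12 | (2E)‑2‑methylbut‑2‑enoyl chloride (tigloyl chloride) | C/C=C(\C)C(=O)Cl | starting material
13 | (2E)‑2‑methylbut‑2‑enoyl fluoride | C/C=C(\C)C(=O)F | intermediate
14 | cesium 2‑[(2R)‑2‑{[(2‑methylpropanoyl)oxy]methyl}oxiran‑2‑yl]‑4‑methoxy‑5‑methylphenolate | [Cs+].[O-]c1cc(C)c(OC)cc1[C@]1(COC(=O)C(C)C)CO1 | intermediate
15 | 2‑[(2R)‑2‑{[(2‑methylpropanoyl)oxy]methyl}oxiran‑2‑yl]‑4‑methoxy‑5‑methylphenyl (2E)‑2‑methylbut‑2‑enoate | C/C=C(\C)C(=O)Oc1cc(C)c(OC)cc1[C@]1(COC(=O)C(C)C)CO1 | target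

## Step count and least certain steps

Total: 7 steps. Longest linear sequence: 7 steps (1 → 15); the route is fully linear.

**Step 5 (key step).**
- What may go wrong: poor discrimination between the two arms, because the bulky ortho-silyloxyaryl group may distort the copper chelate. An aliphatic acyl chloride is also more reactive than the benzoyl chloride of the model reaction, so racemic background acylation and overacylation may compete. The isobutyryl group may shift to the other arm during work-up.
- Fallback: set the stereocentre by asymmetric epoxidation instead. Bromide 3 is lithiated as in step 3 and trapped with 2‑isopropoxy‑4,4,5,5‑tetramethyl‑1,3,2‑dioxaborolane to give the aryl pinacol boronate F1. Suzuki–Miyaura coupling with 2‑bromoprop‑2‑en‑1‑ol (Pd(PPh3)4, aq. K2CO3, dioxane) gives the 2‑arylprop‑2‑en‑1‑ol F2. Sharpless asymmetric epoxidation (Ti(OiPr)4, L‑(+)‑diisopropyl tartrate, t‑BuOOH, 4 Å sieves, CH2Cl2, −20 °C) should give the (S)‑epoxy alcohol F3 by the usual facial rule for 2‑substituted allyl alcohols. Esterification with 9 and pyridine at 0 °C comes back to the route at 11.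

**Step 7.**
- What may go wrong: phenoxide-assisted ionisation of the C8–O bond through an ortho-quinone methide before acylation, which would scramble or destroy the stereocentre. Fluoride cleavage of the hindered silyl ether may be slow, and the primary ester may be attacked.
- Fallback: move the exchange to a stage without an oxirane. Acetonide 7 is treated with CsF and 12 as in step 7 to give the aryl tiglate acetonide F4. Aqueous acetic acid gives the tiglate triol F5. The copper bis(oxazoline) monoacylation with 9 gives the tiglate diol monoester F6. Mitsunobu closure as in step 6 comes back to the route at 15. The cost is an activated aryl ester next to free hydroxyls during the key step.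

**Step 6.**
- What may go wrong: activation of the tertiary benzylic oxygen instead of the primary one, followed by ionisation at C8, which would erode configuration or cause a pinacol-type shift. The acyl group may also shift in 10 before closure.
- Fallback: a two-stage sulfonate displacement. Diol 10 is tosylated selectively at the primary hydroxyl (Bu2SnO cat., TsCl, Et3N, CH2Cl2, 0 °C) to give the (S)‑hydroxy tosylate F7. Once O9 is sulfonylated the ester can no longer reach that arm. DBU in MeCN at 0 °C closes the oxirane and comes back to the route at 11.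

**Step 3.**
- What may go wrong: enolisation of 4 by the hindered aryl nucleophile, retro-Brook silyl shift to carbon before transmetallation, or silyl transfer from the phenol oxygen to the new tertiary alkoxide.
- Fallback: use a non-enolisable, more electrophilic ketone. Bromide 3 is converted into 6 as before and added to diethyl 2‑oxopropanedioate at −78 °C to give the diethyl aryl(hydroxy)malonate F8. Reduction with LiBH4 in THF/MeOH at 0 °C comes back to the route at 8, which also bypasses the acid step 4.

## Further compounds

F1 | step 5 | 2‑[5‑methoxy‑4‑methyl‑2‑(triisopropylsilyloxy)phenyl]‑4,4,5,5‑tetramethyl‑1,3,2‑dioxaborolane | CC(C)[Si](C(C)C)(C(C)C)Oc1cc(C)c(OC)cc1B1OC(C)(C)C(C)(C)O1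
F2 | step 5 | 2‑[5‑methoxy‑4‑methyl‑2‑(triisopropylsilyloxy)phenyl]prop‑2‑en‑1‑ol | CC(C)[Si](C(C)C)(C(C)C)Oc1cc(C)c(OC)cc1C(=C)CO
F3 | step 5 | {(2S)‑2‑[5‑methoxy‑4‑methyl‑2‑(triisopropylsilyloxy)phenyl]oxiran‑2‑yl}methanol | CC(C)[Si](C(C)C)(C(C)C)Oc1cc(C)c(OC)cc1[C@]1(CO)CO1
F4 | step 7 | 2‑(5‑hydroxy‑2,2‑dimethyl‑1,3‑dioxan‑5‑yl)‑4‑methoxy‑5‑methylphenyl (2E)‑2‑methylbut‑2‑enoate | C/C=C(\C)C(=O)Oc1cc(C)c(OC)cc1C1(O)COC(C)(C)OC1
F5 | step 7 | 4‑methoxy‑5‑methyl‑2‑(1,2,3‑trihydroxypropan‑2‑yl)phenyl (2E)‑2‑methylbut‑2‑enoate | C/C=C(\C)C(=O)Oc1cc(C)c(OC)cc1C(O)(CO)CO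
F6 | step 7 | 2‑[(2R)‑1,2‑dihydroxy‑3‑(2‑methylpropanoyloxy)propan‑2‑yl]‑4‑methoxy‑5‑methylphenyl (2E)‑2‑methylbut‑2‑enoate | C/C=C(\C)C(=O)Oc1cc(C)c(OC)cc1[C@](O)(COC(=O)C(C)C)CO
F7 | step 6 | (2S)‑2‑hydroxy‑2‑[5‑methoxy‑4‑methyl‑2‑(triisopropylsilyloxy)phenyl]‑3‑[(4‑methylbenzenesulfonyl)oxy]propyl 2‑methylpropanoate | CC(C)[Si](C(C)C)(C(C)C)Oc1cc(C)c(OC)cc1[C@](O)(COC(=O)C(C)C)COS(=O)(=O)c1ccc(C)cc1
F8 | step 3 | diethyl 2‑hydroxy‑2‑[5‑methoxy‑4‑methyl‑2‑(triisopropylsilyloxy)phenyl]propanedioate | CC(C)[Si](C(C)C)(C(C)C)Oc1cc(C)c(OC)cc1C(O)(C(=O)OCC)C(=O)OCC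
A1 | alternative 1 | {(2R)‑2‑[5‑methoxy‑4‑methyl‑2‑(triisopropylsilyloxy)phenyl]oxiran‑2‑yl}methyl 2‑methylpropanoate | CC(C)[Si](C(C)C)(C(C)C)Oc1cc(C)c(OC)cc1[C@]1(COC(=O)C(C)C)CO1
A2 | alternative 1 | 2‑[5‑methoxy‑4‑methyl‑2‑(triisopropylsilyloxy)phenyl]‑2‑oxoethyl 2‑methylpropanoate | CC(C)[Si](C(C)C)(C(C)C)Oc1cc(C)c(OC)cc1C(=O)COC(=O)C(C)C
A3 | alternative 1 | dimethylsulfoxonium methylide | C[S+](C)(=O)[CH2-]
A4 | alternative 2 | ethyl (2S)‑3‑bromo‑2‑hydroxy‑2‑(2‑hydroxy‑5‑methoxy‑4‑methylphenyl)propanoate | Oc1cc(C)c(OC)cc1[C@](O)(C(=O)OCC)CBr
A5 | alternative 2 | ethyl 3‑bromo‑2‑oxopropanoate | CCOC(=O)C(=O)CBr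
A6 | alternative 3 | (2R)‑2‑[5‑methoxy‑4‑methyl‑2‑(triisopropylsilyloxy)phenyl]but‑3‑ene‑1,2‑diol | CC(C)[Si](C(C)C)(C(C)C)Oc1cc(C)c(OC)cc1[C@](O)(C=C)CO
A7 | alternative 3 | 2‑ethenyl‑2‑[5‑methoxy‑4‑methyl‑2‑(triisopropylsilyloxy)phenyl]oxirane (racemic) | CC(C)[Si](C(C)C)(C(C)C)Oc1cc(C)c(OC)cc1C1(C=C)CO1
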